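Readings and results are simulated on assumed constants; the scatter is artificial.

In a one-step world, first order in substrate, percent against time is one curve for every charge, so the stretch of the time axis is one: that is the zero of the scale. You asked for a quick number, and these runs sit off that zero.

| flask | substrate | gas phase | remark | time |
|---|---|---|---|---|
| dawn | 0.40 M | 120 mM (held) | run made earlier |  |
| noon | 1.6 M | 120 mM (held) | run made earlier |  |
| flask | 0.80 M | 120 mM (held) |  | 4.0 h |

- dawn (time / h: target / %): 0.417: 11.6; 0.833: 17.2; 2.00: 13.8; 4.00: 2.6
- noon (time / h: target / %): 0.417: 6.5; 0.833: 12.0; 2.00: 17.2; 4.00: 15.8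

(readings scatter by 0.5 percentage points)

- the best time, 4.0 h at the latest, for target
- the amount of target, in percent of the substrate charged, at that time
- the first time at which target reaches 13%, in the same percent

- at the start none of the gas phase is in solution
- a reading or a percentage of target counts all its forms, free or not

Dawn at 0.833 h and noon at 2.00 h read the same 17.2%. The flask's charge is twice dawn's and half noon's, so I put it at the midpoint on a log scale. The square root of that time ratio, 1.55, is then my stretch per doubling of the charge, a scaling factor that carries the scatter of the readings. So the flask should read 17.2% near 1.29 h and 15.8% near 2.58 h, with the top between them.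

Your forecast sees “the noon run is stretched about 2.4-fold in time”, but it stretches the flask about 1.45-fold from dawn where I get 1.55. It gives 17.8% (16.8% to 18.8%) at 1.6 h (1.35 h to 1.9 h) and the asked level at 0.63 h (0.56 h to 0.72 h). Its best time lies between my two times, and I would commit to it.

The flask gives 18.0% at 1.62 h and reaches the level at 0.636 h, each inside the forecast's range.

    substrate → decomposition product (k = 8.50 × 10⁻⁷ s⁻¹)
    substrate + dissolved gas → target (k = 0.00310 M⁻¹ s⁻¹)
    dissolved gas + target → over-reacted product (k = 0.00430 M⁻¹ s⁻¹)
    dissolved gas + target → over-reaction product (k = 0.00590 M⁻¹ s⁻¹)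
    gas phase ⇌ dissolved gas, rate k5*(csat - [dissolved gas]) (kL = 0.00100 s⁻¹)
    crystals ⇌ target, rate k6*(cs6 - [target]) while solid is left; crystals form when [target] > cs6 (solubility = 0.470 M, k = 0.0120 s⁻¹)

At the best time the flask holds dissolved gas at 0.0302 M, a quarter of saturation. Stretching dawn's 13.8% at 2.00 h by 1.55 lands at 3.10 h, and the flask holds 12.8% at 3.23 h.

Now take the same flask read at 2.5 h: the stretch puts noon's 15.8% at 2.58 h, so expect about that. Computed, it holds 16.0%.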